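**Strategy.** Ring B (C1, C2, C3, C4, C4a, C8a) is cut into two three-atom halves that meet at C4–C3 and C8a–C1. The C1–C2–C3 half is a 1,3-dielectrophile, trans-(3R,4R)-3,4-dimethyl-β-lactone (acyl carbon = C1, β-carbon = C3). The C4–C4a–C8a half is a 1,3-dinucleophile, a 2-bromo-4,5-dimethoxybenzyl metal. In one flask a copper-catalysed SN2 opening (C4–C3, inversion at C3) and a Parham cycliacylation (C8a–C1) give the cis-2,3-dimethyl-1-tetralone. The step exploits the 1,3-relation of C1 and C3 in ring B and the cis C2/C3 methyl pair, which maps onto the trans-lactone. Reduction and a trans-selective Friedel–Crafts arylation by veratrole then set C1.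

Key step: step 2

Remark: C1–C8a are the tetrahydronaphthalene positions of the target (C1 bears the aryl group, C2 and C3 the methyl groups, C4 is the ring CH2; ring A is the dimethoxybenzo ring, ring B the saturated ring); alcohol 9 is carried on as both C1 epimers because C1 is ionised in step 4.

Step 1
Reactants: 1 (R)-4-methyloxetan-2-one ((R)-β-butyrolactone)
Product: 3 (3R,4R)-3,4-dimethyloxetan-2-one (trans), via lithium enolate 2 (not isolated)
Conditions: LiN(i-Pr)2 (1.05 equiv), THF, −100 to −78 °C; MeI (3 equiv), −78 °C; AcOH quench
Reagents that add atoms: iodomethane, CI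
Why: α-Alkylation of a β-lactone enolate: the planar four-membered lithium enolate 2, in which ring opening by β-elimination is stereoelectronically blocked, should be methylated on the face opposite the C4 methyl group, so the new C3 centre is set trans to C4 (3R) while C4 (R) is untouched.

Step 2
Reactants: 3 (3R,4R)-3,4-dimethyloxetan-2-one; 4 2-bromo-4,5-dimethoxybenzyl bromide
Product: 8 (2R,3R)-6,7-dimethoxy-2,3-dimethyl-3,4-dihydronaphthalen-1(2H)-one, via Grignard reagent 5 (not isolated), via bromo carboxylate 6 (not isolated), via aryllithium 7 (not isolated)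
Conditions: Mg, Et2O, 0 °C (4 to 5); then 3, CuBr·SMe2 (10 mol %), THF–Me2S, −30 to 0 °C; then t-BuLi (3.2 equiv), −78 °C to rt; aq. NH4Cl
Reagents that add atoms: none
Why: The benzylic C–Br of 4 inserts Mg much faster than the aryl C–Br, and Grignard reagent 5, as an organocopper species formed with catalytic CuBr·SMe2, should attack the β-carbon of 3 with alkyl–oxygen cleavage (SN2), which forms C4–C3 and leaves magnesium carboxylate 6. Bromine–lithium exchange at the ortho ring carbon then gives aryllithium 7, whose carbanion adds to the carboxylate carbon (Parham cycliacylation) and forms C8a–C1; the dianionic tetrahedral adduct collapses to the ketone only on work-up, so neither over-addition nor base-mediated epimerisation at C2 should occur in the flask. The closest known reaction types are the copper-mediated opening of β-lactones by Grignard reagents to β-substituted acids and the Parham cyclisation of ortho-bromoaryl alkanoic acids to benzo-fused ketones. Ring B is closed in the second event by a 6-exo-trig attack of C8a on the carboxylate carbon, after the four-membered lactone ring has been opened by the intermolecular SN2 event. No stereocentre is made from a prochiral atom: C3 arises from the (4R) lactone carbon by inversion (the descriptor stays R because the priorities change) and C2 is carried over from step 1, so the trans-lactone is translated into the cis C2/C3 dimethyl pair of ring B. The step needs attack at the β-carbon instead of the acyl carbon, which the soft copper nucleophile and the low temperature should secure, and it needs the two nucleophilic sites of the ring A fragment to act in sequence, which the different rates of benzylic Mg insertion and aryl Br–Li exchange secure.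

Step 3
Reactants: 8 (2R,3R)-6,7-dimethoxy-2,3-dimethyl-3,4-dihydronaphthalen-1(2H)-one
Product: 9 (2R,3R)-6,7-dimethoxy-2,3-dimethyl-1,2,3,4-tetrahydronaphthalen-1-ol (both C1 epimers)
Conditions: NaBH4, CeCl3·7H2O, MeOH, −40 to 0 °C
Reagents that add atoms: none
Why: Luche-type borohydride reduction of the aryl ketone is fast at low temperature under nearly neutral conditions, so the α-stereocentre C2 should not epimerise; the new carbinol centre C1 need not be controlled because it is ionised in step 4.

Step 4
Reactants: 9 (2R,3R)-6,7-dimethoxy-2,3-dimethyl-1,2,3,4-tetrahydronaphthalen-1-ol; 10 veratrole (1,2-dimethoxybenzene)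
Product: 11 (1R,2R,3R)-1-(3,4-dimethoxyphenyl)-6,7-dimethoxy-2,3-dimethyl-1,2,3,4-tetrahydronaphthalene (target)
Conditions: 10 (5 equiv), HBF4·OEt2 (1 equiv), CH2Cl2, −78 to 0 °C
Reagents that add atoms: none
Why: Friedel–Crafts alkylation through the C1 benzylic cation, which is stabilised by the para methoxy group on C6 of ring A; veratrole should attack through its ring position para to a methoxy group on the face of the half-chair cation opposite the C2 methyl group and the pseudo-axial C3 methyl group, which sets C1 trans to C2, i.e. (1R).

Compound list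
1 | (R)-4-methyloxetan-2-one ((R)-β-butyrolactone) | C[C@H]1OC(=O)C1 | starting material
2 | lithium (R)-4-methyl-4H-oxet-2-olate (lithium enolate of 1) | C[C@H]1OC(O[Li])=C1 | intermediate
3 | (3R,4R)-3,4-dimethyloxetan-2-one (trans-β-lactone) | C[C@H]1OC(=O)[C@@H]1C | intermediate
4 | 2-bromo-4,5-dimethoxybenzyl bromide (1-bromo-2-(bromomethyl)-4,5-dimethoxybenzene) | COc1cc(CBr)c(Br)cc1OC | starting material
5 | (2-bromo-4,5-dimethoxybenzyl)magnesium bromide | COc1cc(C[Mg]Br)c(Br)cc1OC | intermediate
6 | bromomagnesium (2R,3R)-4-(2-bromo-4,5-dimethoxyphenyl)-2,3-dimethylbutanoate | Br[Mg]OC(=O)[C@H](C)[C@H](C)Cc1cc(OC)c(OC)cc1Br | intermediate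
7 | bromomagnesium (2R,3R)-4-(2-lithio-4,5-dimethoxyphenyl)-2,3-dimethylbutanoate | [Li]c1cc(OC)c(OC)cc1C[C@@H](C)[C@@H](C)C(=O)O[Mg]Br | intermediate
8 | (2R,3R)-6,7-dimethoxy-2,3-dimethyl-3,4-dihydronaphthalen-1(2H)-one (cis-2,3-dimethyl) | O=C1c2cc(OC)c(OC)cc2C[C@@H](C)[C@H]1C | intermediate
9 | (2R,3R)-6,7-dimethoxy-2,3-dimethyl-1,2,3,4-tetrahydronaphthalen-1-ol, both C1 epimers | OC1c2cc(OC)c(OC)cc2C[C@@H](C)[C@H]1C | intermediate
10 | veratrole (1,2-dimethoxybenzene) | COc1ccccc1OC | starting material
11 | (1R,2R,3R)-1-(3,4-dimethoxyphenyl)-6,7-dimethoxy-2,3-dimethyl-1,2,3,4-tetrahydronaphthalene (1,2-trans, 2,3-cis) | COc1ccc([C@@H]2c3cc(OC)c(OC)cc3C[C@@H](C)[C@H]2C)cc1OC | target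

Total steps: 4. Longest linear sequence: 4 steps (1 → 3 → 8 → 9 → 11); 4 and 10 enter as purchased building blocks.

Steps most likely to fail

Step 2. The benzyl nucleophile may attack the lactone carbonyl or act as a base (elimination to the unsaturated carboxylate) instead of opening at the β-carbon. After bromine–lithium exchange the aryllithium may be protonated, or may add too slowly to the weakly electrophilic magnesium carboxylate, so that the ring does not close. The fallback sets out from 3 and comes back at 8. Lactone 3 would be opened with (3,4-dimethoxybenzyl)magnesium chloride F1 (from 3,4-dimethoxybenzyl chloride and Mg) under CuBr·SMe2 catalysis. After acidic work-up (2R,3R)-4-(3,4-dimethoxyphenyl)-2,3-dimethylbutanoic acid F2 would be isolated. Ring B would then be closed by intramolecular Friedel–Crafts acylation with (CF3CO)2O in CH2Cl2 at 0 °C, at the ring carbon para to a methoxy group, to give 8. The two bonds are then made in two separate operations, and the ring closure is electrophilic instead of anionic.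

Step 1. Self-condensation of the strained enolate with unreacted lactone, or a second methylation, may outrun clean mono-methylation. The fallback sets out from 1 and comes back at 3. Acid-catalysed ethanolysis of 1 (EtOH, cat. H2SO4, acyl–oxygen cleavage) should give ethyl (R)-3-hydroxybutanoate F3, which can also be bought. Fráter–Seebach alkylation of its dianion (LiN(i-Pr)2, 2.2 equiv, MeI, THF, −50 to −20 °C) should give the anti ester ethyl (2R,3R)-3-hydroxy-2-methylbutanoate F4. Saponification (LiOH, THF–H2O) should give (2R,3R)-3-hydroxy-2-methylbutanoic acid F5. Carboxyl activation with PhSO2Cl in pyridine at 0 °C should close the β-lactone with retention at both centres to give 3.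

Step 4. Loss of the C2 proton from the benzylic cation would give the 1,2-dihydronaphthalene, and its reprotonation would scramble C2; attack on the wrong face would give the C1 epimer. The fallback sets out from 8 and comes back at 11. Ketone 8 would be reduced with LiBH(s-Bu)3 in THF at −78 °C, with hydride delivered to the face opposite both methyl groups, to the all-cis alcohol (1R,2R,3R)-6,7-dimethoxy-2,3-dimethyl-1,2,3,4-tetrahydronaphthalen-1-ol F6. Alkylation (NaH, BrCH2CH2OMe, DMF) should give the 2-methoxyethyl ether (1R,2R,3R)-1-(2-methoxyethoxy)-6,7-dimethoxy-2,3-dimethyl-1,2,3,4-tetrahydronaphthalene F7. A stereospecific Kumada coupling of this benzylic ether with 3,4-dimethoxyphenylmagnesium bromide (Ni(cod)2, a zerovalent nickel source, with dppe, PhMe, rt) should proceed with inversion at C1 and give 11 without a free cation.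

Further compounds
F1 | step 2 | (3,4-dimethoxybenzyl)magnesium chloride | COc1ccc(C[Mg]Cl)cc1OC
F2 | step 2 | (2R,3R)-4-(3,4-dimethoxyphenyl)-2,3-dimethylbutanoic acid | OC(=O)[C@H](C)[C@H](C)Cc1ccc(OC)c(OC)c1
F3 | step 1 | ethyl (R)-3-hydroxybutanoate | C[C@@H](O)CC(=O)OCC
F4 | step 1 | ethyl (2R,3R)-3-hydroxy-2-methylbutanoate | C[C@@H](O)[C@@H](C)C(=O)OCC
F5 | step 1 | (2R,3R)-3-hydroxy-2-methylbutanoic acid | C[C@@H](O)[C@@H](C)C(=O)O
F6 | step 4 | (1R,2R,3R)-6,7-dimethoxy-2,3-dimethyl-1,2,3,4-tetrahydronaphthalen-1-ol | O[C@H]1c2cc(OC)c(OC)cc2C[C@@H](C)[C@H]1C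
F7 | step 4 | (1R,2R,3R)-1-(2-methoxyethoxy)-6,7-dimethoxy-2,3-dimethyl-1,2,3,4-tetrahydronaphthalene | COCCO[C@H]1c2cc(OC)c(OC)cc2C[C@@H](C)[C@H]1C
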